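**Retrosynthetic overview**
1. Target 10 ⇒ chromanol 8 + prenyl bromide 9: late ortho C‑prenylation at C8, the carbon between the two ring oxygens.
2. 8 ⇒ 2‑prenylpinosylvin 6: the pyran C–O bond comes from a phenol‑directed asymmetric epoxidation of the only prenyl group, then 6‑endo opening at the tertiary carbon. This sets C3 as R.
3. 6 ⇒ bromoresorcinol 4 + prenylboronate 5 (Suzuki–Miyaura); the bromine fixes the position next to the styryl group.
4. 4 ⇒ 2‑bromo‑3,5‑dimethoxybenzaldehyde 1 + diethyl benzylphosphonate 2 (Horner–Wadsworth–Emmons for the E‑stilbene, then demethylation).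
5. Ring order: both benzene rings are bought; the pyran ring is the only ring made (step 4).

Assumption: 1 is taken as a catalogue compound, and the enantiomer of the ligand in step 4 that gives the R epoxide is to be established on the first run.

**Step 1**
Reactants: 1 2‑bromo‑3,5‑dimethoxybenzaldehyde; 2 diethyl benzylphosphonate
Product: 3 2‑bromo‑1,5‑dimethoxy‑3‑[(E)‑2‑phenylethenyl]benzene
Conditions: KOtBu (1.2 equiv), THF, 0 °C to rt
Reagents that add atoms: none
Why: Horner–Wadsworth–Emmons olefination of an aryl aldehyde with a benzyl phosphonate anion is reliably E‑selective and tolerates the ortho bromide and the methyl ethers.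

**Step 2**
Reactants: 3 2‑bromo‑1,5‑dimethoxy‑3‑[(E)‑2‑phenylethenyl]benzene
Product: 4 4‑bromo‑5‑[(E)‑2‑phenylethenyl]benzene‑1,3‑diol
Conditions: BBr3 (4 equiv), CH2Cl2, −78 °C to rt; H2O
Reagents that add atoms: none
Why: BBr3 cleavage of aryl methyl ethers (bromide attack on the O‑borylated methyl group) is the standard route to free hydroxystilbenes and leaves the aryl bromide and the E‑alkene intact.

**Step 3**
Reactants: 4 4‑bromo‑5‑[(E)‑2‑phenylethenyl]benzene‑1,3‑diol; 5 4,4,5,5‑tetramethyl‑2‑(3‑methylbut‑2‑en‑1‑yl)‑1,3,2‑dioxaborolane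
Product: 6 4‑(3‑methylbut‑2‑en‑1‑yl)‑5‑[(E)‑2‑phenylethenyl]benzene‑1,3‑diol
Conditions: PdCl2(IPent)(3‑chloropyridine) (3 mol%; IPent = 1,3‑bis[2,6‑di(pentan‑3‑yl)phenyl]imidazol‑2‑ylidene), 5 M aq. KOH (5 equiv), 5 (2 equiv), THF, 70 °C, argon
Reagents that add atoms: none
Why: Suzuki–Miyaura coupling of an aryl bromide with a prenylboronate, where the very bulky carbene ligand allows oxidative addition to the hindered, electron‑rich bromide and gives the linear (alpha) prenyl product; the phenols ride through as phenoxides and the bromine dictates the site.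

**Step 4**
Reactants: 6 4‑(3‑methylbut‑2‑en‑1‑yl)‑5‑[(E)‑2‑phenylethenyl]benzene‑1,3‑diol
Product: 8 (3R)‑2,2‑dimethyl‑5‑[(E)‑2‑phenylethenyl]‑3,4‑dihydro‑2H‑chromene‑3,7‑diol, via (R)‑epoxide 7 (not isolated)
Conditions: Hf(OtBu)4 (15 mol%), N,N′‑(trans‑cyclohexane‑1,2‑diyl)bis(N‑hydroxy‑2,2‑diphenylacetamide) (17 mol%, as the single enantiomer that delivers 7), DMPU (30 mol%), 4 Å MS, cumene hydroperoxide (1.3 equiv), toluene, 0 °C; then camphorsulfonic acid (20 mol%), −20 to 0 °C
Reagents that add atoms: cumene hydroperoxide, CC(C)(OO)c1ccccc1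
Why: Proposed new method: the phenol next to the prenyl group binds as a phenoxide to tetravalent hafnium inside the C2‑symmetric bishydroxamate pocket, which holds the trisubstituted alkene (four atoms from oxygen, the spacing of a bishomoallylic alcohol) against the hafnium‑bound cumyl peroxide so that oxygen is delivered to one face and gives (R)‑epoxide 7, while the stilbene, which no bound oxygen can reach, is untouched and the redox‑inert metal does not oxidise the resorcinol; camphorsulfonic acid then lets the same phenol open the epoxide at its tertiary carbon (6‑endo, Markovnikov), which forms the pyran C–O bond without breaking the C3–O bond, so the R configuration is kept; the closest known reactions are the Hf(OtBu)4/bishydroxamic acid asymmetric epoxidation of homoallylic and bishomoallylic alcohols and the racemic VO(acac)2/t‑BuOOH oxidative cyclisation of ortho‑prenylphenols, the untested element being a phenol as directing group.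

**Step 5**
Reactants: 8 (3R)‑2,2‑dimethyl‑5‑[(E)‑2‑phenylethenyl]‑3,4‑dihydro‑2H‑chromene‑3,7‑diol; 9 1‑bromo‑3‑methylbut‑2‑ene
Product: 10 (3R)‑2,2‑dimethyl‑8‑(3‑methylbut‑2‑en‑1‑yl)‑5‑[(E)‑2‑phenylethenyl]‑3,4‑dihydro‑2H‑chromene‑3,7‑diol
Conditions: NaH (1.05 equiv), toluene, 0 °C; then 9 (1.1 equiv), rt
Reagents that add atoms: none
Why: Ortho C‑alkylation of a sodium phenoxide in a non‑polar solvent (tight ion pair shields oxygen, direct displacement at the prenyl CH2); of the two ortho carbons, C8 between the phenoxide and the ring oxygen is doubly activated and open, whereas C6 is shielded by the styryl group, and the C3 stereocentre is not involved.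

**Compound list**
1 | 2‑bromo‑3,5‑dimethoxybenzaldehyde | COc1cc(OC)c(Br)c(C=O)c1 | starting material
2 | diethyl benzylphosphonate | CCOP(=O)(Cc1ccccc1)OCC | starting material
3 | 2‑bromo‑1,5‑dimethoxy‑3‑[(E)‑2‑phenylethenyl]benzene | COc1cc(OC)c(Br)c(/C=C/c2ccccc2)c1 | intermediate
4 | 4‑bromo‑5‑[(E)‑2‑phenylethenyl]benzene‑1,3‑diol | Oc1cc(O)c(Br)c(/C=C/c2ccccc2)c1 | intermediate
5 | 4,4,5,5‑tetramethyl‑2‑(3‑methylbut‑2‑en‑1‑yl)‑1,3,2‑dioxaborolane (prenylboronic acid pinacol ester) | CC(C)=CCB1OC(C)(C)C(C)(C)O1 | starting material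
6 | 4‑(3‑methylbut‑2‑en‑1‑yl)‑5‑[(E)‑2‑phenylethenyl]benzene‑1,3‑diol (2‑prenylpinosylvin) | CC(C)=CCc1c(O)cc(O)cc1/C=C/c1ccccc1 | intermediate
7 | 4‑{[(2R)‑3,3‑dimethyloxiran‑2‑yl]methyl}‑5‑[(E)‑2‑phenylethenyl]benzene‑1,3‑diol | CC1(C)O[C@@H]1Cc1c(O)cc(O)cc1/C=C/c1ccccc1 | intermediate
8 | (3R)‑2,2‑dimethyl‑5‑[(E)‑2‑phenylethenyl]‑3,4‑dihydro‑2H‑chromene‑3,7‑diol | Oc1cc(/C=C/c2ccccc2)c2c(c1)OC(C)(C)[C@H](O)C2 | intermediate
9 | 1‑bromo‑3‑methylbut‑2‑ene (prenyl bromide) | CC(C)=CCBr | starting material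
10 | (3R)‑2,2‑dimethyl‑8‑(3‑methylbut‑2‑en‑1‑yl)‑5‑[(E)‑2‑phenylethenyl]‑3,4‑dihydro‑2H‑chromene‑3,7‑diol | CC(C)=CCc1c(O)cc(/C=C/c2ccccc2)c2c1OC(C)(C)[C@H](O)C2 | target

**Step count and risks**
Total steps: 5. Longest linear sequence: 5 (from 1).

Most likely to fail:

- **Step 4 (proposed new step).** A phenoxide may not organise in the catalyst like an alkoxide, which would give low ee. The epoxide may also close 5‑exo to the dihydrobenzofuran isomer. The fallback uses known chemistry; it sets out from 6 and returns at 8. Both phenols are silylated (t‑BuMe2SiCl, imidazole, DMF) to give 1,3‑bis(tert‑butyldimethylsilyloxy)‑4‑(3‑methylbut‑2‑en‑1‑yl)‑5‑[(E)‑2‑phenylethenyl]benzene F3. Shi epoxidation follows, with the D‑fructose‑derived ketone (1,2:4,5‑di‑O‑isopropylidene‑β‑D‑erythro‑2,3‑hexodiulo‑2,6‑pyranose), KHSO5 (as 2KHSO5·KHSO4·K2SO4) and K2CO3 in MeCN/dimethoxymethane/water at 0 °C. It is stopped at about one equivalent of oxidant so the trisubstituted alkene reacts ahead of the stilbene. This gives 1,3‑bis(tert‑butyldimethylsilyloxy)‑4‑{[(2R)‑3,3‑dimethyloxiran‑2‑yl]methyl}‑5‑[(E)‑2‑phenylethenyl]benzene F4. Bu4NF buffered with AcOH (THF, 0 °C) removes the silyl groups without ionising the phenol, and camphorsulfonic acid in CH2Cl2 at 0 °C closes the ring 6‑endo to 8.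

- **Step 5.** O‑alkylation, C6 alkylation and double alkylation compete, so the yield of a phenoxide C‑prenylation is moderate at best. The fallback sets out from 8 and returns at 10. The phenol is O‑alkylated with methyl 2‑methylbut‑3‑en‑2‑yl carbonate and Pd(PPh3)4 (5 mol%, THF, 0 °C), which gives the branched ether (3R)‑2,2‑dimethyl‑7‑[(2‑methylbut‑3‑en‑2‑yl)oxy]‑5‑[(E)‑2‑phenylethenyl]‑3,4‑dihydro‑2H‑chromen‑3‑ol F5. Aromatic Claisen rearrangement (N,N‑diethylaniline, 130 °C) then delivers the normal prenyl group to the ortho carbon, C8 being favoured over the styryl‑flanked C6, to give 10.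

- **Step 3.** The bromide is flanked on both sides and becomes very electron‑rich as the bis‑phenoxide, so oxidative addition may be slow and protodebromination or branched coupling may intrude. The fallback sets out from 4 and returns at 6. Protection with MOMCl and i‑Pr2NEt in CH2Cl2 gives 2‑bromo‑1,5‑bis(methoxymethoxy)‑3‑[(E)‑2‑phenylethenyl]benzene F1. Bromine–lithium exchange with n‑BuLi in THF at −78 °C (much faster than addition to the stilbene), then CuBr·SMe2 and prenyl bromide 9, gives 1,5‑bis(methoxymethoxy)‑2‑(3‑methylbut‑2‑en‑1‑yl)‑3‑[(E)‑2‑phenylethenyl]benzene F2. Dilute HCl in MeOH at rt removes the acetals to give 6.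

**Further compounds**
F1 | step 3 | 2‑bromo‑1,5‑bis(methoxymethoxy)‑3‑[(E)‑2‑phenylethenyl]benzene | COCOc1cc(OCOC)c(Br)c(/C=C/c2ccccc2)c1
F2 | step 3 | 1,5‑bis(methoxymethoxy)‑2‑(3‑methylbut‑2‑en‑1‑yl)‑3‑[(E)‑2‑phenylethenyl]benzene | COCOc1cc(OCOC)c(CC=C(C)C)c(/C=C/c2ccccc2)c1
F3 | step 4 | 1,3‑bis(tert‑butyldimethylsilyloxy)‑4‑(3‑methylbut‑2‑en‑1‑yl)‑5‑[(E)‑2‑phenylethenyl]benzene | CC(C)=CCc1c(O[Si](C)(C)C(C)(C)C)cc(O[Si](C)(C)C(C)(C)C)cc1/C=C/c1ccccc1
F4 | step 4 | 1,3‑bis(tert‑butyldimethylsilyloxy)‑4‑{[(2R)‑3,3‑dimethyloxiran‑2‑yl]methyl}‑5‑[(E)‑2‑phenylethenyl]benzene | CC1(C)O[C@@H]1Cc1c(O[Si](C)(C)C(C)(C)C)cc(O[Si](C)(C)C(C)(C)C)cc1/C=C/c1ccccc1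
F5 | step 5 | (3R)‑2,2‑dimethyl‑7‑[(2‑methylbut‑3‑en‑2‑yl)oxy]‑5‑[(E)‑2‑phenylethenyl]‑3,4‑dihydro‑2H‑chromen‑3‑ol | C=CC(C)(C)Oc1cc(/C=C/c2ccccc2)c2c(c1)OC(C)(C)[C@H](O)C2
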